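The plan rests on cutting the C3–C4 bond of the lactone ring in the ether-bearing unit. C4, the benzylic carbinol carbon on the aromatic ring, is a disguised formyl carbon, and C3 with its ring oxygen O2 and methyl group is a disguised vinyl ester. An NHC-catalysed intramolecular hydroacylation should isomerise vinyl 2-formylbenzoate 6 into the isochromane-1,4-dione 8, closing the lactone and creating the C3 methyl in one atom-economic operation. The labile C3 of this α-acyloxy ketone then allows one dynamic kinetic transfer hydrogenation to set both stereocentres. Two Mitsunobu inversions at C4 turn the single cis alcohol into both trans units and forge the C4–O–C6′ ether.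

Key step: step 4

Remark: locants follow isochroman-1-one numbering (C1 lactone carbonyl, O2, C3, C4, C4a to C8a). Unprimed locants belong to the unit that carries the C4 aryl ether, primed ones to the unit with the free 4′-hydroxyl. MOM = methoxymethyl; ADDP = 1,1′-(azodicarbonyl)dipiperidine. 3,5-Dihydroxy-4-methoxybenzaldehyde is taken as a catalogue compound.

Step 1
Reactants: 1 3,5-dihydroxy-4-methoxybenzaldehyde
Product: 2 4-methoxy-3,5-bis(methoxymethoxy)benzaldehyde
Conditions: MOMCl, i-Pr2NEt, CH2Cl2, 0 °C → rt
Reagents that add atoms: chloromethyl methyl ether COCCl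
Why: O-alkylation of both phenols as MOM acetals gives groups that survive organolithium, carbene, transfer-hydrogenation and Mitsunobu conditions and later direct the ortho-metalation.

Step 2
Reactants: 2 4-methoxy-3,5-bis(methoxymethoxy)benzaldehyde
Product: 3 5-(dimethoxymethyl)-2-methoxy-1,3-bis(methoxymethoxy)benzene
Conditions: HC(OMe)3, MeOH, PPTS (cat.), rt; Et3N quench
Reagents that add atoms: trimethyl orthoformate COC(OC)OC; methanol CO
Why: Acid-catalysed acetalisation with orthoformate as water scavenger masks the aldehyde against n-BuLi, and brief mild acid at rt should leave the aryl MOM ethers intact.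

Step 3
Reactants: 3 5-(dimethoxymethyl)-2-methoxy-1,3-bis(methoxymethoxy)benzene
Product: 6 vinyl 6-formyl-3-methoxy-2,4-bis(methoxymethoxy)benzoate, via aryllithium 4 (not isolated), via acetal vinyl ester 5 (not isolated)
Conditions: n-BuLi, TMEDA, THF, −78 → −20 °C; cannulate into ClCO2CH=CH2 (excess), THF, −78 °C; then AcOH/H2O/THF, rt
Reagents that add atoms: vinyl chloroformate C=COC(Cl)=O; water O
Why: Directed ortho-metalation at the only ring C–H position (both are equivalent, each flanked by the acetal and a MOM ether), single acylation of the hindered aryllithium by the chloroformate under inverse addition, and mild aqueous acid hydrolysis of the benzaldehyde acetal should give the vinyl ester aldehyde.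

Step 4
Reactants: 6 vinyl 6-formyl-3-methoxy-2,4-bis(methoxymethoxy)benzoate
Product: 8 7-methoxy-6,8-bis(methoxymethoxy)-3-methylisochromane-1,4-dione (racemic at C3), via Breslow enaminol 7 (not isolated)
Conditions: 2-mesityl-6,7-dihydro-5H-pyrrolo[2,1-c][1,2,4]triazol-2-ium chloride (15 mol%), DBU (10 mol%), 1,4-dioxane, 100 °C
Reagents that add atoms: none
Why: Proposed new method: the free carbene adds to the formyl group of 6 and proton transfer gives the Breslow enaminol 7, whose nucleophilic carbon (the future C4) bonds to the oxygen-bearing vinyl carbon (the future C3) while its O–H proton is delivered to the terminal CH2 in a concerted, asynchronous ene-type transition state, after which the carbene is expelled to leave the C4 ketone. The closest known reaction is the NHC-catalysed intramolecular hydroacylation of unactivated olefins that turns 2-allyloxybenzaldehydes into 3-methylchroman-4-ones; a vinyl ester has not been used as the olefin, but its polarisation (proton-accepting terminal carbon, electrophilic oxygen-bearing carbon) matches the proton-first transition state. The lactone ring is closed in the 6-exo-trig mode at the internal vinyl carbon; the 7-endo alternative would require protonation of the oxygen-bearing carbon and is disfavoured by both polarity and the five-membered C–O–H···C=C geometry. The one new stereocentre, C3, forms racemic and is deliberately left uncontrolled, because it sits alpha to the C4 ketone and is set in step 5. The step needs chemoselectivity for C–C bond formation over acyl transfer from the activated vinyl ester to the carbene, the base or the aldehyde-derived alkoxide (which would collapse to a phthalide); the two ortho substituents flanking the ester carbonyl (the C8 MOM ether and C4a) shield it, and the base is kept below the azolium loading so that no free amidine remains.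

Step 5
Reactants: 8 7-methoxy-6,8-bis(methoxymethoxy)-3-methylisochromane-1,4-dione
Product: 9 (3R,4R)-4-hydroxy-7-methoxy-6,8-bis(methoxymethoxy)-3-methylisochroman-1-one (cis alcohol)
Conditions: RuCl[(S,S)-TsDPEN](p-cymene) (2 mol%), HCO2H/Et3N (5:2), EtOAc, 30 °C
Reagents that add atoms: none
Why: Asymmetric transfer hydrogenation with dynamic kinetic resolution (Noyori–Ikariya type): C3 racemises through the enol under the amine buffer, the (S,S)-catalyst should deliver hydride to the aryl ketone face predicted by the CH/π model (4R) and anti to the C3 methyl group, so that the faster-reacting (3R)-ketone gives the cis (3R,4R) alcohol.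

Step 6
Reactants: 9 (3R,4R)-4-hydroxy-7-methoxy-6,8-bis(methoxymethoxy)-3-methylisochroman-1-one
Product: 11 (3R,4S)-7-methoxy-6,8-bis(methoxymethoxy)-3-methyl-1-oxoisochroman-4-yl formate (trans), via alkoxytriphenylphosphonium ion 10 (not isolated)
Conditions: HCO2H, PPh3, DIAD, THF, 0 °C → rt
Reagents that add atoms: formic acid O=CO
Why: Mitsunobu esterification displaces the activated benzylic C4 oxygen by formate in SN2 fashion with inversion, converting the cis alcohol into the trans (3R,4S) ester needed for the hydroxyl-bearing unit while C3 is untouched.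

Step 7
Reactants: 11 (3R,4S)-7-methoxy-6,8-bis(methoxymethoxy)-3-methyl-1-oxoisochroman-4-yl formate
Product: 12 (3R,4S)-6,8-dihydroxy-7-methoxy-3-methyl-1-oxoisochroman-4-yl formate
Conditions: TFA, CH2Cl2, H2O (2 equiv), 0 °C → rt; evaporate
Reagents that add atoms: none
Why: Aryl MOM acetals are cleaved by trifluoroacetic acid (acetal hydrolysis), whereas the secondary formate, the lactone and the methyl ether should be inert in the absence of an alcohol nucleophile.

Step 8
Reactants: 9 (3R,4R)-4-hydroxy-7-methoxy-6,8-bis(methoxymethoxy)-3-methylisochroman-1-one; 12 (3R,4S)-6,8-dihydroxy-7-methoxy-3-methyl-1-oxoisochroman-4-yl formate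
Product: 14 (3R,4S)-8-hydroxy-7-methoxy-6-{[(3R,4S)-7-methoxy-6,8-bis(methoxymethoxy)-3-methyl-1-oxoisochroman-4-yl]oxy}-3-methyl-1-oxoisochroman-4-yl formate, via alkoxytributylphosphonium ion 13 (not isolated)
Conditions: PBu3, ADDP, THF/toluene, 0 °C → rt
Reagents that add atoms: none
Why: Mitsunobu etherification in its trialkylphosphine/azodicarboxamide (Tsunoda) variant, whose smaller and less ionisation-prone alkoxytributylphosphonium ion suits the hindered benzylic C4 of 9: the 6′-OH of 12 (para to the lactone carbonyl, the more acidic and the only non-chelated phenol) should displace the activated C4 oxygen with SN2 inversion to give the trans (3R,4S) aryl ether, the 8′-OH being held in a hydrogen bond to C1′=O and the 4′-oxygen being blocked as the formate.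

Step 9
Reactants: 14 (3R,4S)-8-hydroxy-7-methoxy-6-{[(3R,4S)-7-methoxy-6,8-bis(methoxymethoxy)-3-methyl-1-oxoisochroman-4-yl]oxy}-3-methyl-1-oxoisochroman-4-yl formate
Product: 15 (3R,4S)-4-{[(3R,4S)-4,8-dihydroxy-7-methoxy-3-methyl-1-oxoisochroman-6-yl]oxy}-6,8-dihydroxy-7-methoxy-3-methylisochroman-1-one (target)
Conditions: HCl (1.25 M in MeOH), CH2Cl2 co-solvent, rt
Reagents that add atoms: none
Why: Acid-catalysed methanolysis (transacetalisation and transesterification) should remove both MOM groups and the formate in one operation without touching a stereocentre, the benzylic C4–OAr ether being protected from ionisation by the ortho lactone carbonyl.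

Compound list
1 | 3,5-dihydroxy-4-methoxybenzaldehyde | COc1c(O)cc(C=O)cc1O | starting material
2 | 4-methoxy-3,5-bis(methoxymethoxy)benzaldehyde | COCOc1cc(C=O)cc(OCOC)c1OC | intermediate
3 | 5-(dimethoxymethyl)-2-methoxy-1,3-bis(methoxymethoxy)benzene | COCOc1cc(C(OC)OC)cc(OCOC)c1OC | intermediate
4 | [2-(dimethoxymethyl)-5-methoxy-4,6-bis(methoxymethoxy)phenyl]lithium (formed in situ) | [Li]c1c(C(OC)OC)cc(OCOC)c(OC)c1OCOC | intermediate
5 | vinyl 6-(dimethoxymethyl)-3-methoxy-2,4-bis(methoxymethoxy)benzoate (formed in situ) | C=COC(=O)c1c(C(OC)OC)cc(OCOC)c(OC)c1OCOC | intermediate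
6 | vinyl 6-formyl-3-methoxy-2,4-bis(methoxymethoxy)benzoate | C=COC(=O)c1c(C=O)cc(OCOC)c(OC)c1OCOC | intermediate
7 | Breslow enaminol from 6 and the N-mesityl triazolylidene (formed in situ) | OC(=C1N(c2c(C)cc(C)cc2C)N=C2CCCN12)c1cc(OCOC)c(OC)c(OCOC)c1C(=O)OC=C | intermediate
8 | 7-methoxy-6,8-bis(methoxymethoxy)-3-methylisochromane-1,4-dione (racemic, C3 labile) | CC1OC(=O)c2c(OCOC)c(OC)c(OCOC)cc2C1=O | intermediate
9 | (3R,4R)-4-hydroxy-7-methoxy-6,8-bis(methoxymethoxy)-3-methylisochroman-1-one | C[C@H]1OC(=O)c2c(OCOC)c(OC)c(OCOC)cc2[C@H]1O | intermediate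
10 | {[(3R,4R)-7-methoxy-6,8-bis(methoxymethoxy)-3-methyl-1-oxoisochroman-4-yl]oxy}triphenylphosphonium ion (formed in situ) | C[C@H]1OC(=O)c2c(OCOC)c(OC)c(OCOC)cc2[C@H]1O[P+](c1ccccc1)(c1ccccc1)c1ccccc1 | intermediate
11 | (3R,4S)-7-methoxy-6,8-bis(methoxymethoxy)-3-methyl-1-oxoisochroman-4-yl formate | C[C@H]1OC(=O)c2c(OCOC)c(OC)c(OCOC)cc2[C@@H]1OC=O | intermediate
12 | (3R,4S)-6,8-dihydroxy-7-methoxy-3-methyl-1-oxoisochroman-4-yl formate | C[C@H]1OC(=O)c2c(O)c(OC)c(O)cc2[C@@H]1OC=O | intermediate
13 | {[(3R,4R)-7-methoxy-6,8-bis(methoxymethoxy)-3-methyl-1-oxoisochroman-4-yl]oxy}tributylphosphonium ion (formed in situ) | C[C@H]1OC(=O)c2c(OCOC)c(OC)c(OCOC)cc2[C@H]1O[P+](CCCC)(CCCC)CCCC | intermediate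
14 | (3R,4S)-8-hydroxy-7-methoxy-6-{[(3R,4S)-7-methoxy-6,8-bis(methoxymethoxy)-3-methyl-1-oxoisochroman-4-yl]oxy}-3-methyl-1-oxoisochroman-4-yl formate | COc1c(OCOC)cc2c(c1OCOC)C(=O)O[C@H](C)[C@H]2Oc1cc2c(c(O)c1OC)C(=O)O[C@H](C)[C@H]2OC=O | intermediate
15 | (3R,4S)-4-{[(3R,4S)-4,8-dihydroxy-7-methoxy-3-methyl-1-oxoisochroman-6-yl]oxy}-6,8-dihydroxy-7-methoxy-3-methylisochroman-1-one | COc1c(O)cc2c(c1O)C(=O)O[C@H](C)[C@H]2Oc1cc2c(c(O)c1OC)C(=O)O[C@H](C)[C@H]2O | target

Total step count: 9. Longest linear sequence: 9 steps (1 → 2 → 3 → 6 → 8 → 9 → 11 → 12 → 14 → 15; part of alcohol 9 is carried through steps 6 and 7 and rejoins the rest of 9 in step 8).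

Steps most likely to fail

Step 4 (carries the label). Acyl transfer from the activated vinyl ester may outrun C–C bond formation, collapsing the substrate toward a phthalide and consuming the carbene. The closure may also be slow because the ester must reach its disfavoured s-trans conformer, and the product may suffer base-induced enediol acyl migration. The fallback forms the same bond by radical instead of polar means and uses the known iron-hydride (MHAT) alkene–carbonyl reductive cyclisation. It sets out from 6: hydrogen-atom transfer (Fe(acac)3, PhSiH3, EtOH, 60 °C) to the terminal vinyl carbon should give the α-acyloxy radical at C3, which closes 6-exo onto the formyl carbon. Reduction of the resulting alkoxy radical should give the racemic diastereomer mixture of 4-hydroxy-7-methoxy-6,8-bis(methoxymethoxy)-3-methylisochroman-1-one F1. Dess–Martin oxidation (CH2Cl2, NaHCO3) brings the route back at dione 8.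

Step 5. The amine buffer may trigger acyl migration with ring contraction of the α-acyloxy ketone, or facial and cis/trans selection may be insufficient. The fallback separates reduction from resolution and sets out from 8. Luche reduction (NaBH4, CeCl3·7H2O, MeOH, −78 °C) should give the racemic cis alcohol rac-(3R*,4R*)-4-hydroxy-7-methoxy-6,8-bis(methoxymethoxy)-3-methylisochroman-1-one F2 by hydride attack anti to the methyl group. Lipase kinetic resolution (Candida antarctica lipase B, vinyl acetate, MTBE) should then acylate the (3S,4S) enantiomer to (3S,4S)-7-methoxy-6,8-bis(methoxymethoxy)-3-methyl-1-oxoisochroman-4-yl acetate F3. The unreacted (3R,4R) alcohol is separated by chromatography, and the route is rejoined at 9.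

Step 8. Elimination across C3–C4 to the isocoumarin (the C3 hydrogen is anti to the activated C4 oxygen in the cis alcohol) or partial ionisation at C4 with loss of clean inversion may compete with the SN2 displacement. The fallback decouples activation from displacement and sets out from 9. Sulfonylation (Ms2O, Et3N, CH2Cl2, −20 °C) should give (3R,4R)-7-methoxy-6,8-bis(methoxymethoxy)-3-methyl-1-oxoisochroman-4-yl methanesulfonate F4. Williamson displacement by the caesium 6′-phenoxide of 12 (Cs2CO3, DMF, 0 °C) with inversion should give the protected dimer, and the route is rejoined at 14.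

Further compounds
F1 | step 4 | 4-hydroxy-7-methoxy-6,8-bis(methoxymethoxy)-3-methylisochroman-1-one (racemic diastereomer mixture) | CC1OC(=O)c2c(OCOC)c(OC)c(OCOC)cc2C1O
F2 | step 5 | rac-cis-4-hydroxy-7-methoxy-6,8-bis(methoxymethoxy)-3-methylisochroman-1-one (both enantiomers written) | C[C@H]1OC(=O)c2c(OCOC)c(OC)c(OCOC)cc2[C@H]1O.C[C@@H]1OC(=O)c2c(OCOC)c(OC)c(OCOC)cc2[C@@H]1O
F3 | step 5 | (3S,4S)-7-methoxy-6,8-bis(methoxymethoxy)-3-methyl-1-oxoisochroman-4-yl acetate | C[C@@H]1OC(=O)c2c(OCOC)c(OC)c(OCOC)cc2[C@@H]1OC(C)=O
F4 | step 8 | (3R,4R)-7-methoxy-6,8-bis(methoxymethoxy)-3-methyl-1-oxoisochroman-4-yl methanesulfonate | C[C@H]1OC(=O)c2c(OCOC)c(OC)c(OCOC)cc2[C@H]1OS(C)(=O)=O
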